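**Plan**

- Ring numbering used below: carbocycle C1–C10 (C1=C10, CH3 = C14 on C10), epoxide C4–C5 (CH2OH = C15 on C4), lactone O on C6, acrylate carbons C11–C13 on C7, ester O on C8.
- Enabling feature: the only C=C inside the ten-membered ring, Z-C1=C10 flanked by C2H2 and C9H2, is cut into C1–SO2–C10. The carbocycle is therefore made as an 11-membered thiacycle and contracted by one atom with loss of SO2 (Ramberg–Bäcklund). Because C8–O is β to C10, sulfur can be brought to C10 by conjugate addition to a C8 propenyl ketone.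
- Further cuts: S–C1 (S-alkylation), C8–C9 (Weinreb amide + propenyl Grignard), C6–C7 (Evans aldol), C3–C4 (cuprate addition to an alkynoate), lactone C12–O6, side-chain ester C–O.
- Forward order of rings: epoxide (step 6), 11-membered sulfide (step 18), ten-membered carbocycle (step 21), α-methylene lactone (step 23); the side-chain ester is attached last.
- Stereochemistry: C4/C5 from Sharpless epoxidation, C6/C7 from the Evans syn-aldol, C8 from the Evans–Tishchenko 1,3-anti reduction (which also tells O6 from O8), Z-olefin from the cis-fused episulfone, side-chain E-olefin from a stabilised Wittig reaction.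

Key step: step 21

Remark on the chemistry: C10 (the sulfur-bearing methine made in step 15) is carried as an epimer mixture from 23 to 32, and enone 22 as an E/Z mixture. Both converge because C10 becomes sp2 in step 21, so the SMILES carry no descriptor at these places (the same holds for S in 29 and C1 in 31 and 32).

**Route**

Step 1
Reactants: 1 prop-2-yn-1-ol
Product: 2 1-methoxy-4-[(prop-2-yn-1-yloxy)methyl]benzene
Conditions: NaH, PMBCl, Bu4NI (cat.), THF, 0 → 23 °C
Reagents that add atoms: 4-methoxybenzyl chloride COc1ccc(CCl)cc1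
Why: Williamson etherification; the PMB ether on the future C15 oxygen should outlast every later step and is removed oxidatively at the end.

Step 2
Reactants: 2 1-methoxy-4-[(prop-2-yn-1-yloxy)methyl]benzene
Product: 3 methyl 4-[(4-methoxybenzyl)oxy]but-2-ynoate
Conditions: n-BuLi, THF, −78 °C; ClCO2Me, −78 → 0 °C
Reagents that add atoms: methyl chloroformate COC(=O)Cl
Why: C-acylation of the lithium acetylide with a chloroformate should give the alkynoate acceptor (future C4–C6, C15).

Step 3
Reactants: 3 methyl 4-[(4-methoxybenzyl)oxy]but-2-ynoate; 4 3-chloropropan-1-ol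
Product: 6 methyl (Z)-6-hydroxy-3-{[(4-methoxybenzyl)oxy]methyl}hex-2-enoate, via Normant reagent 5 (not isolated)
Conditions: 4, i-PrMgCl, THF, −20 °C, then Mg, reflux; CuBr·SMe2 (0.5 equiv per 5), THF, −78 °C; 3, −78 °C; aq. NH4Cl at −78 °C
Reagents that add atoms: none
Why: syn-carbocupration of the alkynoate (organocuprate conjugate addition) and cold protonation of the vinylcopper should place the new C1–C3 chain cis to H, i.e. trans to the ester, which is the geometry the trans-epoxide needs.

Step 4
Reactants: 6 methyl (Z)-6-hydroxy-3-{[(4-methoxybenzyl)oxy]methyl}hex-2-enoate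
Product: 7 methyl (Z)-6-chloro-3-{[(4-methoxybenzyl)oxy]methyl}hex-2-enoate
Conditions: NCS, PPh3, CH2Cl2, −20 → 23 °C
Reagents that add atoms: N-chlorosuccinimide O=C1CCC(=O)N1Cl
Why: Appel-type chlorination of the primary alcohol should install an inert C1 leaving group that is used only in the S-alkylation of step 18.

Step 5
Reactants: 7 methyl (Z)-6-chloro-3-{[(4-methoxybenzyl)oxy]methyl}hex-2-enoate
Product: 8 (Z)-6-chloro-3-{[(4-methoxybenzyl)oxy]methyl}hex-2-en-1-ol
Conditions: DIBAL-H, CH2Cl2, −78 → 0 °C; Rochelle salt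
Reagents that add atoms: none
Why: 1,2-reduction of the enoate by DIBAL-H should give the allylic alcohol with unchanged olefin geometry.

Step 6
Reactants: 8 (Z)-6-chloro-3-{[(4-methoxybenzyl)oxy]methyl}hex-2-en-1-ol
Product: 9 [(2R,3S)-3-(3-chloropropyl)-3-{[(4-methoxybenzyl)oxy]methyl}oxiran-2-yl]methanol
Conditions: Ti(Oi-Pr)4 (cat.), D-(−)-diethyl tartrate, t-BuOOH, 4 Å MS, CH2Cl2, −20 °C
Reagents that add atoms: tert-butyl hydroperoxide CC(C)(C)OO
Why: Sharpless asymmetric epoxidation of a 3,3-disubstituted (geraniol-type) primary allylic alcohol; D-(−)-tartrate should deliver oxygen to the face that gives C4 S and C5 R (ring numbering), and the olefin geometry makes the epoxide trans with respect to the C3 and C6 bonds.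

Step 7
Reactants: 9 [(2R,3S)-3-(3-chloropropyl)-3-{[(4-methoxybenzyl)oxy]methyl}oxiran-2-yl]methanol
Product: 10 (2S,3S)-3-(3-chloropropyl)-3-{[(4-methoxybenzyl)oxy]methyl}oxirane-2-carbaldehyde
Conditions: TEMPO (cat.), PhI(OAc)2, CH2Cl2, 23 °C
Reagents that add atoms: none
Why: TEMPO/PhI(OAc)2 oxidation of the primary alcohol is non-basic, so the epoxide centre α to the aldehyde should stay intact (descriptor changes by CIP only).

Step 8
Reactants: 11 4-methoxy-2-methylidene-4-oxobutanoic acid (itaconic acid 4-methyl ester)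
Product: 12 methyl 3-(hydroxymethyl)but-3-enoate
Conditions: BH3·SMe2, THF, −10 → 0 °C
Reagents that add atoms: none
Why: borane reduces the free carboxylic acid chemoselectively in the presence of the methyl ester, giving the future C12 at the alcohol level.

Step 9
Reactants: 12 methyl 3-(hydroxymethyl)but-3-enoate
Product: 13 methyl 3-({[tert-butyl(dimethyl)silyl]oxy}methyl)but-3-enoate
Conditions: TBSCl, imidazole, CH2Cl2, 0 °C
Reagents that add atoms: tert-butyldimethylsilyl chloride CC(C)(C)[Si](C)(C)Cl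
Why: prompt silylation should prevent lactonisation of the γ-hydroxy ester and mask C12–OH until step 22.

Step 10
Reactants: 13 methyl 3-({[tert-butyl(dimethyl)silyl]oxy}methyl)but-3-enoate
Product: 14 3-({[tert-butyl(dimethyl)silyl]oxy}methyl)but-3-enoic acid
Conditions: LiOH, THF/H2O, 0 °C; then 1 M HCl to pH 4
Reagents that add atoms: lithium hydroxide [Li+].[OH-]
Why: cold saponification should give the β,γ-unsaturated acid without migration of the 1,1-disubstituted double bond.

Step 11
Reactants: 14 3-({[tert-butyl(dimethyl)silyl]oxy}methyl)but-3-enoic acid; 15 (S)-4-benzyl-1,3-oxazolidin-2-one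
Product: 17 (S)-4-benzyl-3-[3-({[tert-butyl(dimethyl)silyl]oxy}methyl)but-3-enoyl]-1,3-oxazolidin-2-one, via mixed pivalic anhydride 16 (not isolated)
Conditions: PivCl, Et3N, THF, −20 °C; then 15, LiCl, −20 → 23 °C
Reagents that add atoms: none
Why: N-acylation of the Evans auxiliary through the mixed pivalic anhydride under LiCl/Et3N conditions avoids strong base and double-bond migration.

Step 12
Reactants: 17 (S)-4-benzyl-3-[3-({[tert-butyl(dimethyl)silyl]oxy}methyl)but-3-enoyl]-1,3-oxazolidin-2-one; 10 (2S,3S)-3-(3-chloropropyl)-3-{[(4-methoxybenzyl)oxy]methyl}oxirane-2-carbaldehyde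
Product: 19 (S)-4-benzyl-3-[(2S,3S)-2-(3-{[tert-butyl(dimethyl)silyl]oxy}prop-1-en-2-yl)-3-[(2R,3S)-3-(3-chloropropyl)-3-{[(4-methoxybenzyl)oxy]methyl}oxiran-2-yl]-3-hydroxypropanoyl]-1,3-oxazolidin-2-one, via Z-boron enolate 18 (not isolated)
Conditions: Bu2BOTf, i-Pr2NEt, CH2Cl2, −78 → 0 °C; 10, −78 → −10 °C; pH 7 buffer, MeOH, 30% H2O2, 0 °C
Reagents that add atoms: none
Why: Evans syn-aldol reaction; the Z(O)-boron enolate reacts at its α-carbon through a Zimmerman–Traxler chair, and the (S)-benzyl auxiliary should set C7 and C6 (6,7-syn, the relationship that later gives the trans-lactone), overriding the bias of the epoxy aldehyde.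

Step 13
Reactants: 19 syn-aldol adduct
Product: 20 (2S,3S)-2-(3-{[tert-butyl(dimethyl)silyl]oxy}prop-1-en-2-yl)-3-[(2R,3S)-3-(3-chloropropyl)-3-{[(4-methoxybenzyl)oxy]methyl}oxiran-2-yl]-3-hydroxy-N-methoxy-N-methylpropanamide
Conditions: MeNHOMe·HCl, AlMe3, CH2Cl2, −20 → 0 °C; Rochelle salt
Reagents that add atoms: N,O-dimethylhydroxylamine hydrochloride CNOC.Cl
Why: Weinreb transamidation of the β-hydroxy imide by the aluminium amide (assisted by the C6 aluminium alkoxide); the low temperature should spare the epoxide.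

Step 14
Reactants: 20 Weinreb amide; 21 prop-1-enylmagnesium bromide (E/Z mixture, THF solution)
Product: 22 propenyl ketone (C8 ketone conjugated with C9=C10; C6–OH free; otherwise as 20)
Conditions: 21 (3 equiv), THF, −78 → 0 °C; cold aq. NH4Cl
Reagents that add atoms: none
Why: Grignard addition to a Weinreb amide stops at the chelated tetrahedral intermediate, so the enone (C8–C10 and C14) should form without over-addition; the first equivalent only deprotonates the C6 hydroxyl.

Step 15
Reactants: 22 propenyl ketone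
Product: 23 β-acetylthio ketone (AcS on C10, epimer mixture; C6–OH; C8 ketone)
Conditions: AcSH, Et3N (10 mol %), CH2Cl2, 0 °C, exclusion of light
Reagents that add atoms: thioacetic acid CC(=O)S
Why: thia-Michael addition of thioacetic acid to the enone puts sulfur on C10; the new centre is not controlled and need not be, and the mild conditions should avoid retro-aldol and conjugation of the β,γ-double bond.

Step 16
Reactants: 23 β-acetylthio ketone
Product: 24 O6-acetate C8-alcohol (C6 and C8 oxygens 1,3-anti; AcS on C10)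
Conditions: SmI2 (30 mol %), MeCHO (6 equiv), THF, −10 °C
Reagents that add atoms: acetaldehyde CC=O
Why: Evans–Tishchenko reduction; the samarium-bound hemiacetal formed from O6 and acetaldehyde delivers hydride intramolecularly to C8 through a chair-like transition state, which should set C8 1,3-anti to C6 and leave O6 as the acetate, so the two secondary oxygens are differentiated.

Step 17
Reactants: 24 O6-acetate C8-alcohol
Product: 25 C8 tert-butyldimethylsilyl ether of 24
Conditions: TBSOTf, 2,6-lutidine, CH2Cl2, −78 °C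
Reagents that add atoms: tert-butyldimethylsilyl triflate CC(C)(C)[Si](C)(C)OS(=O)(=O)C(F)(F)F
Why: cold silylation of the free C8 hydroxyl before any basic step fixes the O6/O8 differentiation.

Step 18
Reactants: 25 C8 silyl ether
Product: 27 11-membered cyclic sulfide (S bridges C1 and C10; C6–OH free; C8–OTBS; C12–OTBS; C15–OPMB), via chloro thiol 26 (not isolated)
Conditions: DIBAL-H, CH2Cl2, −78 °C, Rochelle-salt work-up; crude thiol: Cs2CO3, NaI (cat.), degassed DMF (1 mM), 23 → 40 °C
Reagents that add atoms: none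
Why: reductive removal of both acetyl groups at −78 °C avoids base-induced silyl migration, and the caesium thiolate should then displace the primary chloride (iodide-assisted SN2) under high dilution to close the 11-membered thiacycle, a macrocyclic thioether formation.

Step 19
Reactants: 27 cyclic sulfide alcohol
Product: 28 C6 triethylsilyl ether of 27
Conditions: TESOTf, 2,6-lutidine, CH2Cl2, −78 °C
Reagents that add atoms: triethylsilyl triflate CC[Si](CC)(CC)OS(=O)(=O)C(F)(F)F
Why: silylation of the last free hydroxyl, so that the key step meets no alkoxide; TES is chosen so that it leaves together with the primary TBS group in step 22.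

Step 20
Reactants: 28 cyclic sulfide
Product: 30 11-membered cyclic sulfone, via cyclic sulfoxide 29 (not isolated)
Conditions: TPAP (10 mol %), NMO (4 equiv), 4 Å MS, MeCN, 23 → 40 °C
Reagents that add atoms: N-methylmorpholine N-oxide C[N+]1([O-])CCOCC1
Why: TPAP/NMO oxidises sulfides to sulfones under neutral conditions and should leave the 1,1-disubstituted alkene, the epoxide, the PMB ether and the silyl ethers untouched.

Step 21
Reactants: 30 11-membered cyclic sulfone
Product: 33 (1(10)Z)-configured ten-membered carbocycle (C6–OTES; C8–OTBS; C12–OTBS; C15–OPMB; 4,5-epoxide), via α-bromosulfone 31 (not isolated), via episulfone 32 (not isolated)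
Conditions: BrCl2C–CCl2Br, KOH/Al2O3, t-BuOH/THF, 0 → 23 °C
Reagents that add atoms: none
Why: In-situ Ramberg–Bäcklund reaction: deprotonation α to the sulfone and bromine transfer from the halocarbon give α-bromosulfone 31, the second α-carbanion closes the thiirane 1,1-dioxide 32 by intramolecular 1,3-displacement (3-exo-tet, inversion at the bromine-bearing carbon), and cheletropic loss of SO2 turns the 11-membered thiacycle into the ten-membered carbocycle with the new C1=C10 double bond. The closest known reaction type is the Ramberg–Bäcklund ring contraction of medium and large cyclic sulfones, which has been used for trisubstituted olefins in medium rings of sesquiterpene lactones. No stereocentre is created; the element to control is the olefin geometry, and since SO2 extrusion is stereospecific the Z-olefin should follow from the cis-fused episulfone (C2 and C9 on the same side of the three-membered ring), the less strained fusion on a ten-membered perimeter, which is accessible because the α-bromosulfone and the episulfone C1–H epimerise under the basic conditions. The step needs chemoselectivity for the two sulfone α-positions, which is secured because every hydroxyl is protected, no carbonyl group is present, and the epoxide could only be reached through a 4-exo attack at its fully substituted carbon or a 5-endo attack. Bromination at either α-carbon leads to the same episulfone, so its regiochemistry is irrelevant, and the C10 epimer mixture carried since step 15 converges here.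

Step 22
Reactants: 33 ten-membered carbocycle
Product: 34 6,12-diol (C6–OH and allylic C12–OH free; C8–OTBS; C15–OPMB)
Conditions: HF·pyridine, pyridine, THF, 0 °C
Reagents that add atoms: none
Why: buffered HF·pyridine should cleave the secondary TES ether and the primary allylic TBS ether much faster than the hindered secondary TBS ether on O8, and is mild enough for the epoxide.

Step 23
Reactants: 34 6,12-diol
Product: 36 α-methylene-γ-lactone (6,12-olide; C8–OTBS; C15–OPMB), via lactol 35 (not isolated)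
Conditions: MnO2 (excess), CH2Cl2, 23 °C
Reagents that add atoms: none
Why: MnO2 oxidises only the allylic primary alcohol; the enal closes with O6 to the five-membered lactol (5-exo-trig), which is oxidised further to the lactone, trans-fused because C6 and C7 are already set, while O8 is blocked so that the 8,12-olide cannot form.

Step 24
Reactants: 36 α-methylene-γ-lactone
Product: 37 C8 alcohol (8-hydroxy-6,12-olide; C15–OPMB)
Conditions: HF·pyridine, THF, 0 → 23 °C
Reagents that add atoms: none
Why: fluoride cleavage of the remaining silyl ether under weakly acidic conditions, which the α-methylene lactone and the epoxide should tolerate.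

Step 25
Reactants: 38 2-[(4-methoxybenzyl)oxy]acetaldehyde; 39 ethyl 2-(triphenyl-λ5-phosphanylidene)propanoate
Product: 40 ethyl (E)-4-[(4-methoxybenzyl)oxy]-2-methylbut-2-enoate
Conditions: CH2Cl2, 23 °C
Reagents that add atoms: none
Why: Wittig reaction of a stabilised ylide is E-selective and gives the tiglate-type side chain.

Step 26
Reactants: 40 ethyl (E)-4-[(4-methoxybenzyl)oxy]-2-methylbut-2-enoate
Product: 41 (E)-4-[(4-methoxybenzyl)oxy]-2-methylbut-2-enoic acid
Conditions: LiOH, THF/MeOH/H2O, 23 °C; then 1 M HCl to pH 3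
Reagents that add atoms: lithium hydroxide [Li+].[OH-]
Why: saponification of the hindered enoate without loss of the E geometry.

Step 27
Reactants: 37 C8 alcohol; 41 (E)-4-[(4-methoxybenzyl)oxy]-2-methylbut-2-enoic acid
Product: 43 bis-PMB ether of the target, via mixed Yamaguchi anhydride 42 (not isolated)
Conditions: 2,4,6-Cl3C6H2COCl, Et3N, THF, 23 °C; then 37, DMAP, toluene, 23 °C
Reagents that add atoms: none
Why: Yamaguchi esterification acylates the hindered secondary C8 hydroxyl with retention at C8 and is compatible with the α-methylene lactone and the epoxide.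

Step 28
Reactants: 43 bis-PMB ether
Product: 44 CNP0187639.2 (target)
Conditions: DDQ, CH2Cl2/pH 7 buffer, 0 → 23 °C
Reagents that add atoms: none
Why: oxidative cleavage of both PMB ethers with DDQ under buffered, near-neutral conditions should free C15–OH and the side-chain hydroxyl without Payne rearrangement or transannular opening of the epoxide.

**Compound list**

1 | prop-2-yn-1-ol | C#CCO | starting material
2 | 1-methoxy-4-[(prop-2-yn-1-yloxy)methyl]benzene | C#CCOCc1ccc(OC)cc1 | intermediate
3 | methyl 4-[(4-methoxybenzyl)oxy]but-2-ynoate | COC(=O)C#CCOCc1ccc(OC)cc1 | intermediate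
4 | 3-chloropropan-1-ol | OCCCCl | starting material
5 | Normant reagent, chloromagnesium 3-(chloromagnesio)propan-1-olate | Cl[Mg]CCCO[Mg]Cl | intermediate
6 | methyl (Z)-6-hydroxy-3-{[(4-methoxybenzyl)oxy]methyl}hex-2-enoate | COC(=O)/C=C(/CCCO)COCc1ccc(OC)cc1 | intermediate
7 | methyl (Z)-6-chloro-3-{[(4-methoxybenzyl)oxy]methyl}hex-2-enoate | COC(=O)/C=C(/CCCCl)COCc1ccc(OC)cc1 | intermediate
8 | (Z)-6-chloro-3-{[(4-methoxybenzyl)oxy]methyl}hex-2-en-1-ol | OC/C=C(/CCCCl)COCc1ccc(OC)cc1 | intermediate
9 | [(2R,3S)-3-(3-chloropropyl)-3-{[(4-methoxybenzyl)oxy]methyl}oxiran-2-yl]methanol | ClCCC[C@@]1(COCc2ccc(OC)cc2)O[C@@H]1CO | intermediate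
10 | (2S,3S)-3-(3-chloropropyl)-3-{[(4-methoxybenzyl)oxy]methyl}oxirane-2-carbaldehyde | ClCCC[C@@]1(COCc2ccc(OC)cc2)O[C@@H]1C=O | intermediate
11 | 4-methoxy-2-methylidene-4-oxobutanoic acid (itaconic acid 4-methyl ester) | C=C(CC(=O)OC)C(=O)O | starting material
12 | methyl 3-(hydroxymethyl)but-3-enoate | C=C(CO)CC(=O)OC | intermediate
13 | methyl 3-({[tert-butyl(dimethyl)silyl]oxy}methyl)but-3-enoate | C=C(CO[Si](C)(C)C(C)(C)C)CC(=O)OC | intermediate
14 | 3-({[tert-butyl(dimethyl)silyl]oxy}methyl)but-3-enoic acid | C=C(CO[Si](C)(C)C(C)(C)C)CC(=O)O | intermediate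
15 | (S)-4-benzyl-1,3-oxazolidin-2-one | O=C1N[C@@H](Cc2ccccc2)CO1 | starting material
16 | mixed pivalic anhydride of 14 | C=C(CO[Si](C)(C)C(C)(C)C)CC(=O)OC(=O)C(C)(C)C | intermediate
17 | (S)-4-benzyl-3-[3-({[tert-butyl(dimethyl)silyl]oxy}methyl)but-3-enoyl]-1,3-oxazolidin-2-one | C=C(CO[Si](C)(C)C(C)(C)C)CC(=O)N1[C@@H](Cc2ccccc2)COC1=O | intermediate
18 | Z-dibutylboron enolate of 17 | C=C(CO[Si](C)(C)C(C)(C)C)/C=C(\OB(CCCC)CCCC)N1[C@@H](Cc2ccccc2)COC1=O | intermediate
19 | syn-aldol adduct (C6–OH, C7 branch, imide at C8) | ClCCC[C@@]1(COCc2ccc(OC)cc2)O[C@@H]1[C@@H](O)[C@H](C(=C)CO[Si](C)(C)C(C)(C)C)C(=O)N1[C@@H](Cc2ccccc2)COC1=O | intermediate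
20 | Weinreb amide (N-methoxy-N-methylamide at C8) | ClCCC[C@@]1(COCc2ccc(OC)cc2)O[C@@H]1[C@@H](O)[C@H](C(=C)CO[Si](C)(C)C(C)(C)C)C(=O)N(C)OC | intermediate
21 | prop-1-enylmagnesium bromide (E/Z mixture) | CC=C[Mg]Br | starting material
22 | propenyl ketone (C8 ketone, C9=C10 as E/Z mixture) | ClCCC[C@@]1(COCc2ccc(OC)cc2)O[C@@H]1[C@@H](O)[C@H](C(=C)CO[Si](C)(C)C(C)(C)C)C(=O)C=CC | intermediate
23 | β-acetylthio ketone (AcS on C10, epimer mixture) | ClCCC[C@@]1(COCc2ccc(OC)cc2)O[C@@H]1[C@@H](O)[C@H](C(=C)CO[Si](C)(C)C(C)(C)C)C(=O)CC(C)SC(C)=O | intermediate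
24 | O6-acetate C8-alcohol (6,8-anti) | ClCCC[C@@]1(COCc2ccc(OC)cc2)O[C@@H]1[C@@H](OC(C)=O)[C@H](C(=C)CO[Si](C)(C)C(C)(C)C)[C@H](O)CC(C)SC(C)=O | intermediate
25 | C8 tert-butyldimethylsilyl ether of 24 | ClCCC[C@@]1(COCc2ccc(OC)cc2)O[C@@H]1[C@@H](OC(C)=O)[C@H](C(=C)CO[Si](C)(C)C(C)(C)C)[C@H](O[Si](C)(C)C(C)(C)C)CC(C)SC(C)=O | intermediate
26 | chloro thiol (C1–Cl, C6–OH, C8–OTBS, C10–SH) | ClCCC[C@@]1(COCc2ccc(OC)cc2)O[C@@H]1[C@@H](O)[C@H](C(=C)CO[Si](C)(C)C(C)(C)C)[C@H](O[Si](C)(C)C(C)(C)C)CC(C)S | intermediate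
27 | 11-membered cyclic sulfide, C6–OH free | S1CCC[C@@]2(COCc3ccc(OC)cc3)O[C@@H]2[C@@H](O)[C@H](C(=C)CO[Si](C)(C)C(C)(C)C)[C@H](O[Si](C)(C)C(C)(C)C)CC1C | intermediate
28 | 11-membered cyclic sulfide, C6–OTES | S1CCC[C@@]2(COCc3ccc(OC)cc3)O[C@@H]2[C@@H](O[Si](CC)(CC)CC)[C@H](C(=C)CO[Si](C)(C)C(C)(C)C)[C@H](O[Si](C)(C)C(C)(C)C)CC1C | intermediate
29 | cyclic sulfoxide | O=S1CCC[C@@]2(COCc3ccc(OC)cc3)O[C@@H]2[C@@H](O[Si](CC)(CC)CC)[C@H](C(=C)CO[Si](C)(C)C(C)(C)C)[C@H](O[Si](C)(C)C(C)(C)C)CC1C | intermediate
30 | 11-membered cyclic sulfone | O=S1(=O)CCC[C@@]2(COCc3ccc(OC)cc3)O[C@@H]2[C@@H](O[Si](CC)(CC)CC)[C@H](C(=C)CO[Si](C)(C)C(C)(C)C)[C@H](O[Si](C)(C)C(C)(C)C)CC1C | intermediate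
31 | α-bromosulfone (Br on C1) | O=S1(=O)C(Br)CC[C@@]2(COCc3ccc(OC)cc3)O[C@@H]2[C@@H](O[Si](CC)(CC)CC)[C@H](C(=C)CO[Si](C)(C)C(C)(C)C)[C@H](O[Si](C)(C)C(C)(C)C)CC1C | intermediate
32 | cis-fused episulfone (thiirane 1,1-dioxide across C1 and C10) | O=S1(=O)C2CC[C@@]3(COCc4ccc(OC)cc4)O[C@@H]3[C@@H](O[Si](CC)(CC)CC)[C@H](C(=C)CO[Si](C)(C)C(C)(C)C)[C@H](O[Si](C)(C)C(C)(C)C)CC12C | intermediate
33 | (1(10)Z)-ten-membered carbocycle, fully protected | C=C(CO[Si](C)(C)C(C)(C)C)[C@@H]1[C@H](O[Si](C)(C)C(C)(C)C)C/C(C)=C\CC[C@@]2(COCc3ccc(OC)cc3)O[C@@H]2[C@H]1O[Si](CC)(CC)CC | intermediate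
34 | 6,12-diol (C8–OTBS, C15–OPMB) | C=C(CO)[C@@H]1[C@H](O[Si](C)(C)C(C)(C)C)C/C(C)=C\CC[C@@]2(COCc3ccc(OC)cc3)O[C@@H]2[C@H]1O | intermediate
35 | lactol (C12 hemiacetal with O6) | C=C1C(O)O[C@H]2[C@H]1[C@H](O[Si](C)(C)C(C)(C)C)C/C(C)=C\CC[C@@]1(COCc3ccc(OC)cc3)O[C@H]21 | intermediate
36 | α-methylene-γ-lactone (C8–OTBS, C15–OPMB) | C=C1C(=O)O[C@H]2[C@H]1[C@H](O[Si](C)(C)C(C)(C)C)C/C(C)=C\CC[C@@]1(COCc3ccc(OC)cc3)O[C@H]21 | intermediate
37 | C8 alcohol (8-hydroxy-6,12-olide, C15–OPMB) | C=C1C(=O)O[C@H]2[C@H]1[C@H](O)C/C(C)=C\CC[C@@]1(COCc3ccc(OC)cc3)O[C@H]21 | intermediate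
38 | 2-[(4-methoxybenzyl)oxy]acetaldehyde | O=CCOCc1ccc(OC)cc1 | starting material
39 | ethyl 2-(triphenyl-λ5-phosphanylidene)propanoate | CCOC(=O)C(C)=P(c1ccccc1)(c1ccccc1)c1ccccc1 | starting material
40 | ethyl (E)-4-[(4-methoxybenzyl)oxy]-2-methylbut-2-enoate | CCOC(=O)/C(C)=C/COCc1ccc(OC)cc1 | intermediate
41 | (E)-4-[(4-methoxybenzyl)oxy]-2-methylbut-2-enoic acid | OC(=O)/C(C)=C/COCc1ccc(OC)cc1 | intermediate
42 | mixed anhydride of 41 with 2,4,6-trichlorobenzoic acid | O=C(OC(=O)/C(C)=C/COCc1ccc(OC)cc1)c1c(Cl)cc(Cl)cc1Cl | intermediate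
43 | bis-PMB ether of the target | C=C1C(=O)O[C@H]2[C@H]1[C@H](OC(=O)/C(C)=C/COCc3ccc(OC)cc3)C/C(C)=C\CC[C@@]1(COCc3ccc(OC)cc3)O[C@H]21 | intermediate
44 | CNP0187639.2 | C=C1C(=O)O[C@H]2[C@H]1[C@H](OC(=O)/C(C)=C/CO)C/C(C)=C\CC[C@@]1(CO)O[C@H]21 | target

**Count**

Total steps: 28. Longest linear sequence: 22 steps (steps 1–7, 12–24, 27, 28).

**Steps most likely to fail**

1. Step 21 (ring contraction). What may go wrong: poor control of the olefin geometry, or transannular opening of the epoxide by the α-sulfonyl carbanion under the equilibrating KOH conditions. The fallback is the classical stepwise Ramberg–Bäcklund sequence, in which the halogen is placed before the base step so that closure runs at low temperature with a non-nucleophilic base. It sets out from sulfide 28: NCS (CCl4, 0 °C) chlorinates the α-methylene carbon C1 to give the α-chloro sulfide F1 (the C10 regioisomer would converge as well). mCPBA/NaHCO3 (CH2Cl2, −20 °C) oxidises it to the α-chloro sulfone F2. KOt-Bu in THF at −78 → 0 °C then closes and collapses the episulfone, and the route is rejoined at 33.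

2. Step 18 (macrocyclic S-alkylation). What may go wrong: oligomerisation, or attack of the C10 thiolate on the epoxide in competition with displacement at C1. The fallback reverses the order of the two C–S bond formations so that ring closure is a reversible conjugate addition. It sets out from enone 22: KSAc/NaI (DMF, 23 °C) displaces the chloride to give the C1 thioacetate enone F3. Hydrazine acetate (DMF, 0 °C) frees the thiol, which with catalytic Et3N in dilute CH2Cl2 adds to the enone to give the 11-membered β-keto sulfide F4. Evans–Tishchenko reduction as in step 16 gives the macrocyclic O6-acetate C8-alcohol F5, and TBSOTf/2,6-lutidine gives the C8 silyl ether F6. DIBAL-H at −78 °C removes the acetate, and the route is rejoined at 27.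

3. Step 16 (Evans–Tishchenko reduction). What may go wrong: incomplete intramolecular hydride transfer, retro-aldol cleavage, or acetyl migration between O6 and O8. The fallback separates reduction and differentiation. It sets out from 23: Evans–Saksena hydroxyl-directed reduction (Me4NBH(OAc)3, MeCN/AcOH, −30 °C) gives the anti-1,3-diol F7. Site-selective silylation of the less hindered C8 hydroxyl (TBSCl, imidazole, DMF, 0 °C) gives the mono-silyl ether F8. S-Deacetylation with hydrazine acetate and cyclisation with Cs2CO3/NaI in dilute DMF then lead through thiol 26 to 27.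

Further compounds
F1 | step 21 | α-chloro sulfide (Cl on C1) | S1C(Cl)CC[C@@]2(COCc3ccc(OC)cc3)O[C@@H]2[C@@H](O[Si](CC)(CC)CC)[C@H](C(=C)CO[Si](C)(C)C(C)(C)C)[C@H](O[Si](C)(C)C(C)(C)C)CC1C
F2 | step 21 | α-chloro sulfone (Cl on C1) | O=S1(=O)C(Cl)CC[C@@]2(COCc3ccc(OC)cc3)O[C@@H]2[C@@H](O[Si](CC)(CC)CC)[C@H](C(=C)CO[Si](C)(C)C(C)(C)C)[C@H](O[Si](C)(C)C(C)(C)C)CC1C
F3 | step 18 | C1 thioacetate enone | CC(=O)SCCC[C@@]1(COCc2ccc(OC)cc2)O[C@@H]1[C@@H](O)[C@H](C(=C)CO[Si](C)(C)C(C)(C)C)C(=O)C=CC
F4 | step 18 | 11-membered β-keto sulfide (C6–OH, C8 ketone) | S1CCC[C@@]2(COCc3ccc(OC)cc3)O[C@@H]2[C@@H](O)[C@H](C(=C)CO[Si](C)(C)C(C)(C)C)C(=O)CC1C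
F5 | step 18 | macrocyclic O6-acetate C8-alcohol | S1CCC[C@@]2(COCc3ccc(OC)cc3)O[C@@H]2[C@@H](OC(C)=O)[C@H](C(=C)CO[Si](C)(C)C(C)(C)C)[C@H](O)CC1C
F6 | step 18 | macrocyclic O6-acetate C8 silyl ether | S1CCC[C@@]2(COCc3ccc(OC)cc3)O[C@@H]2[C@@H](OC(C)=O)[C@H](C(=C)CO[Si](C)(C)C(C)(C)C)[C@H](O[Si](C)(C)C(C)(C)C)CC1C
F7 | step 16 | anti-1,3-diol (C6–OH, C8–OH, AcS on C10) | ClCCC[C@@]1(COCc2ccc(OC)cc2)O[C@@H]1[C@@H](O)[C@H](C(=C)CO[Si](C)(C)C(C)(C)C)[C@H](O)CC(C)SC(C)=O
F8 | step 16 | C8 mono-silyl ether (C6–OH, AcS on C10) | ClCCC[C@@]1(COCc2ccc(OC)cc2)O[C@@H]1[C@@H](O)[C@H](C(=C)CO[Si](C)(C)C(C)(C)C)[C@H](O[Si](C)(C)C(C)(C)C)CC(C)SC(C)=O
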